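# Proposed total synthesis of juglanin A by B-alkyl Suzuki–Miyaura macrocyclization

**Numbering used throughout.** 1 2-methoxyresorcinol; 2 aryl iminium chloride (in flask); 3 2,4-dihydroxy-3-methoxybenzaldehyde; 4 its 4-O-benzyl ether; 5 the 4-O-benzyl-2-O-methoxymethyl aldehyde; 6 (3-ethoxycarbonylpropyl)triphenylphosphonium bromide; 7 its ylide (in flask); 8 styrenyl ester; 9 saturated phenol ester; 10 (5-bromo-2-methoxyphenyl)boronic acid; 11 diaryl ether ester; 12 aluminium hemiacetal (in flask); 13 aldehyde; 14 vinylmagnesium bromide; 15 allylic alcohol; 16 allylic silyl ether; 17 alkylborane (in flask); 18 macrocyclic silyl ether; 19 macrocyclic alcohol; 20 macrocyclic ketone methoxymethyl ether; 21 juglanin A.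

Atom labels: the chain is C1 (on ring B) to C7 (on ring A). Ring A: A1 bears C7, A3 the ether oxygen, A4 the methoxy group. Ring B: B1 bears C1, B2 the hydroxyl, B3 the methoxy group, B4 the ether oxygen.

## Analysis of the target

Juglanin A (21) is a diaryl ether heptanoid: two benzene rings joined by one ether oxygen and by a seven-carbon chain, which together close a 15-membered meta,para-cyclophane. On ring A the chain (A1) is meta to the ether oxygen (A3) and para to the methoxy group (A4). Ring B carries four contiguous substituents (chain at B1, hydroxyl at B2, methoxy at B3, ether oxygen at B4), with the chain para to the ether oxygen. The chain is saturated apart from a ketone at C5, and there is no stereocentre, so nothing has to be set or preserved. The sensitive groups are the electron-rich free phenol at B2, which is easily oxidized, and the ketone with enolizable methylenes at C4 and C6; the methyl ethers and the diaryl ether are robust. The synthesis is hard for two reasons: the para-bridged ring B must bend to fit a 15-membered ring, so any ring closure fights strain as well as entropy, and the two phenolic oxygens of ring B (B2 and B4) must be told apart. The strategy rests on the A1–C7 bond. A1 is an unhindered aryl carbon that can carry bromine, C7 is a primary carbon that can carry boron once a C6=C7 vinyl group is hydroborated, and the neighbouring C5 is then an allylic carbinol, one oxidation below the ketone.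

## Retrosynthetic reasoning

**21 back to 18 (no skeletal bond cut).** The B2 phenol of 21 is masked as the methoxymethyl ether 20, and the C5 ketone of 20 is traced to alcohol 19 and its silyl ether 18. A ketone at C5 next to a C6=C7 alkene would be a vinyl ketone, which a borane would reduce or add to in conjugate fashion. With C5 as a silyl-protected carbinol the alkene is an ordinary terminal olefin. The forward steps are fluoride desilylation, oxidation while the phenol is still masked, and acid cleavage of the acetal.

**18 to 16 through 17 (A1–C7 cut).** This is the only chain-to-ring bond that joins an sp2 carbon free of ortho substituents to a primary sp3 carbon. The alternative ring bond, at the ether oxygen, joins two ortho-methoxy-flanked carbons and would need forcing conditions in the ring-closing mode. Cutting A1–C7 leaves bromine on ring A and, through alkylborane 17, a vinyl group in 16. What is gained is that the hindered diaryl ether can be made early, between two molecules, and that the precursor 16 is a stable compound. The forward reaction must place boron on C7 only and must couple within one molecule.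

**16 to 13 and 14 (C5–C6 cut).** The silyl ether 16 comes from allylic alcohol 15, and 15 from aldehyde 13 and the vinyl Grignard reagent 14. This brings in C6 and C7 in one step and creates the C5 oxygen. The new centre may be racemic. Aldehyde 13 is the half-reduced form of ester 11, reached through the aluminium hemiacetal 12.

**11 to 9 and 10 (A3–O cut).** The ether is cut so that the oxygen stays on ring B as phenol 9 and ring A arrives as boronic acid 10, which already holds the methoxy group and the bromine in the right places. A copper-mediated oxidative coupling at room temperature is chosen because it does not touch the C–Br bond needed later. Phenol 9 has a single free hydroxyl, so the regiochemistry is not left to a steric preference between two hydroxyls.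

**9 to 5 and 6 (C1=C2 cut).** Phenol 9 comes from the styrenyl ester 8 by hydrogenation, which saturates C1=C2 and removes the benzyl group together. This is done before any bromine is in the molecule. Ester 8 is the Wittig product of aldehyde 5 and the ylide 7 from phosphonium salt 6, which supplies C2–C5 with C5 at the ester level. An ester-bearing salt is used so that no separate esterification is needed.

**5 to 1 (functional group changes on ring B).** The two hydroxyls are distinguished at the aldehyde stage. In 3 the hydroxyl para to the formyl group is free and more acidic, and the ortho one is chelated. Benzylation therefore gives 4, and the remaining hydroxyl is then capped as the methoxymethyl ether 5. Aldehyde 3 arises by formylation of the symmetrical 1 through iminium salt 2. Both positions that are ortho to one hydroxyl and para to the other are equivalent, so only one product is possible.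

## Alternatives that were turned down

**Alternative 1: ring A from a 2-pyrone.** Here ring A is built, not bought. The A2–A3 and A1–A6 bonds are cut, leading to A2, a 3-aryloxy-4-methoxy-2-pyrone tethered through ring B and the ketal-protected chain to a terminal alkyne. On heating, the alkyne would add across the pyrone diene in an intramolecular [4+2] reaction. The bridged adduct would expel its lactone bridge and aromatize, so ring A and the 15-membered ring would appear together in the benzyl ether ketal A1. Ketal hydrolysis and hydrogenolysis would then give 21.
- For: no metal is needed, and two bonds and two rings form in one step. C5 stays at the ketone oxidation level throughout, which is better than the chosen plan, where two steps are spent adjusting C5.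
- Against: a pyrone carrying two oxygen donors and an unactivated alkyne are a poorly matched diene and dienophile, so high temperature is required. The tether is far too long to give the entropic help of the usual short-tether cases, yet the transition state must already bend ring B. A long tether also does not fix the orientation: the alkyne can add the other way round and place the chain para to the ether oxygen, giving a less strained regioisomer. A2 itself needs a multistep pyrone synthesis, whereas ring A with the correct pattern is available as 10.
- Comparison: the chosen plan fixes the regiochemistry by the position of bromine and closes the ring at moderate temperature.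

**Alternative 2: 15-endo radical cyclization.** The C2–C3 bond is cut. The precursor A4 carries a 2-arylethyl iodide on ring B and a vinyl ketone (C3=C4–C5=O) on the ring A arm. With a stannane chain carrier at high dilution, the primary C2 radical would add to the terminal carbon C3, and the resulting α-keto radical would be reduced to A3, the acetate of 21.
- For: a nucleophilic alkyl radical and an electron-poor alkene are polarity matched, and the endo mode is the normal one for large rings. The ketone is already in place, so one deacetylation finishes the synthesis. On end-game step count this is stronger than the chosen plan (one step after closure against three).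
- Against: ring closure competes with hydrogen transfer to the open-chain radical. Lowering the hydride concentration is the only remedy, and it also slows the chain. The strain of this cyclophane should make closure slower than in the flexible chains for which the reaction type is known. A4 combines a β-arylethyl iodide, which eliminates to a styrene, with a vinyl ketone, which polymerizes and adds nucleophiles, so the steps just before closure run on fragile material.
- Comparison: the chosen plan offers a stable precursor (16) and a closure in which both reacting ends sit on one palladium atom before the bond forms.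

**Alternative 3: enone ring-closing metathesis.** The C3=C4 bond is cut. The precursor A6 has a butenyl group on ring B and a vinyl ketone on the ring A arm. A ruthenium carbene catalyst would join the two alkenes, with loss of the two terminal methylene groups, to give the macrocyclic E-enone A5. One hydrogenation would saturate the alkene and remove the benzyl group.
- For: the functional-group tolerance is high and the end game is short (two steps after closure against three). On that point it is as strong as or slightly stronger than the chosen plan.
- Against: metathesis is reversible, so the outcome drifts toward the thermodynamic mixture. A trans enone makes C3, C4, C5 and their neighbours coplanar and adds strain to a ring that must already bend ring B, so the ring–chain equilibrium should favour cyclic dimers and oligomers. The electron-poor vinyl ketone end engages the carbene slowly, the catalyst loads on the butenyl end, and homodimerization there is easy. A vinyl ketone must again be carried.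
- Comparison: the chosen plan closes the ring by an irreversible reductive elimination under kinetic control, with every chain carbon sp3 at the moment of closure.

Key step: step 10

## Route

Remark on the chemistry: the target is taken as drawn, without stereodescriptors. C5 in 15–19 is racemic and ends as the ketone, and any conformational chirality of the cyclophane is not controlled.

Step 1
Reactants: 1 2-methoxyresorcinol (2-methoxybenzene-1,3-diol)
Product: 3 2,4-dihydroxy-3-methoxybenzaldehyde, via aryl iminium chloride 2 (not isolated)
Conditions: POCl3, DMF, MeCN, 0 °C → rt; then H2O, 50 °C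
Reagents that add atoms: N,N-dimethylformamide (CN(C)C=O); water (O)
Why: Vilsmeier–Haack formylation; the chloroiminium ion attacks the position para to one hydroxyl and ortho to the other (the two such positions are equivalent by symmetry, the third free position is meta to both hydroxyls), and the iminium salt 2 deactivates the ring against a second attack before it is hydrolysed to the aldehyde.

Step 2
Reactants: 3 2,4-dihydroxy-3-methoxybenzaldehyde
Product: 4 4-(benzyloxy)-2-hydroxy-3-methoxybenzaldehyde
Conditions: BnBr (1.05 equiv), NaHCO3, MeCN, 80 °C
Reagents that add atoms: benzyl bromide (BrCc1ccccc1)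
Why: Regioselective Williamson etherification; the 4-hydroxyl, para to the formyl group, is the more acidic and is free, whereas the 2-hydroxyl is held in a hydrogen bond to the carbonyl oxygen, so a weak base should alkylate only the former.

Step 3
Reactants: 4 4-(benzyloxy)-2-hydroxy-3-methoxybenzaldehyde
Product: 5 4-(benzyloxy)-3-methoxy-2-(methoxymethoxy)benzaldehyde
Conditions: NaH, DMF, 0 °C; then MOMCl, 0 °C → rt
Reagents that add atoms: chloromethyl methyl ether (COCCl)
Why: Williamson-type O-alkylation of the sodium phenoxide with an α-chloro ether; full deprotonation by NaH breaks the chelate that makes this hydroxyl sluggish, and the aldehyde has no enolizable hydrogen.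

Step 4
Reactants: 5 4-(benzyloxy)-3-methoxy-2-(methoxymethoxy)benzaldehyde; 6 (3-ethoxycarbonylpropyl)triphenylphosphonium bromide
Product: 8 ethyl (Z)-5-[4-(benzyloxy)-3-methoxy-2-(methoxymethoxy)phenyl]pent-4-enoate, via phosphonium ylide 7 (not isolated)
Conditions: 6, NaN(SiMe3)2, THF, −78 °C; then 5, −78 °C → rt
Reagents that add atoms: none
Why: Wittig olefination with a non-stabilized ylide whose ester is remote; a hindered amide base at low temperature forms the ylide without attacking the ester, and the alkene geometry (mainly Z expected) is irrelevant because step 5 saturates the bond.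

Step 5
Reactants: 8 ethyl (Z)-5-[4-(benzyloxy)-3-methoxy-2-(methoxymethoxy)phenyl]pent-4-enoate
Product: 9 ethyl 5-[4-hydroxy-3-methoxy-2-(methoxymethoxy)phenyl]pentanoate
Conditions: H2 (1 atm), Pd/C (10%), EtOAc, rt
Reagents that add atoms: none
Why: Heterogeneous catalytic hydrogenation saturates the C1=C2 bond and hydrogenolyses the benzyl ether in the same operation; the methoxymethyl ether, the methyl ether and the ester are inert under neutral conditions, and no halogen is yet present.

Step 6
Reactants: 9 ethyl 5-[4-hydroxy-3-methoxy-2-(methoxymethoxy)phenyl]pentanoate; 10 (5-bromo-2-methoxyphenyl)boronic acid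
Product: 11 ethyl 5-[4-(5-bromo-2-methoxyphenoxy)-3-methoxy-2-(methoxymethoxy)phenyl]pentanoate
Conditions: Cu(OAc)2 (1.5 equiv), pyridine, 4 Å MS, CH2Cl2, dry air, rt
Reagents that add atoms: none
Why: Chan–Lam oxidative C–O coupling; the aryl group passes from boron to the divalent copper phenoxide, oxidation to trivalent copper and reductive elimination give the diaryl ether, and air returns the copper to its divalent state. The C–Br bond is inert to copper at room temperature and 9 has only one free hydroxyl, so the regiochemistry is unambiguous.

Step 7
Reactants: 11 ethyl 5-[4-(5-bromo-2-methoxyphenoxy)-3-methoxy-2-(methoxymethoxy)phenyl]pentanoate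
Product: 13 5-[4-(5-bromo-2-methoxyphenoxy)-3-methoxy-2-(methoxymethoxy)phenyl]pentanal, via aluminium hemiacetal 12 (not isolated)
Conditions: i-Bu2AlH (1.1 equiv), CH2Cl2, −78 °C; MeOH, then aq KNaC4H4O6 (potassium sodium tartrate)
Reagents that add atoms: none
Why: Partial reduction of an ester; at −78 °C one hydride adds and the tetrahedral aluminium hemiacetal 12 persists until the quench, which releases the aldehyde. Aryl bromide, acetal and aryl ethers do not react.

Step 8
Reactants: 13 5-[4-(5-bromo-2-methoxyphenoxy)-3-methoxy-2-(methoxymethoxy)phenyl]pentanal; 14 vinylmagnesium bromide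
Product: 15 rac-7-[4-(5-bromo-2-methoxyphenoxy)-3-methoxy-2-(methoxymethoxy)phenyl]hept-1-en-3-ol
Conditions: 14, THF, −78 → 0 °C; aq NH4Cl
Reagents that add atoms: none
Why: Grignard 1,2-addition to the aldehyde creates C5 as a racemic allylic carbinol (no control is needed because C5 ends as a ketone); bromine–magnesium exchange at the aryl bromide does not compete with a vinyl Grignard reagent at low temperature.

Step 9
Reactants: 15 rac-7-[4-(5-bromo-2-methoxyphenoxy)-3-methoxy-2-(methoxymethoxy)phenyl]hept-1-en-3-ol
Product: 16 rac-tert-butyl({7-[4-(5-bromo-2-methoxyphenoxy)-3-methoxy-2-(methoxymethoxy)phenyl]hept-1-en-3-yl}oxy)dimethylsilane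
Conditions: TBSCl, imidazole, DMF, rt
Reagents that add atoms: tert-butyldimethylsilyl chloride (CC(C)(C)[Si](C)(C)Cl)
Why: Imidazole-promoted silylation of a secondary alcohol; the silyl ether keeps the hydroxyl from consuming borane and from binding palladium in step 10 and adds bulk next to the alkene.

Step 10
Reactants: 16 rac-tert-butyl({7-[4-(5-bromo-2-methoxyphenoxy)-3-methoxy-2-(methoxymethoxy)phenyl]hept-1-en-3-yl}oxy)dimethylsilane
Product: 18 racemic macrocyclic C5 silyl ether (15-membered cyclophane; C5 OSi(t-Bu)Me2; B2 OCH2OMe), via B-alkyl-9-BBN borane 17 (not isolated)
Conditions: 9-BBN dimer, THF, 0 °C → rt; then syringe-pump addition to PdCl2(dppf) (10 mol %), AsPh3, Cs2CO3, DMF/THF/H2O, 60 °C, final concentration about 2 mM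
Reagents that add atoms: none
Why: 9-BBN adds across the monosubstituted C6=C7 alkene of 16 through a four-centre transition state with boron on the terminal carbon C7, giving 17 while the aryl bromide stays untouched because no palladium is present yet. When 17 is fed slowly into the catalyst solution, zerovalent palladium (formed in the flask from PdCl2(dppf)) inserts into the A1–Br bond, the base-bound borate hands its primary C7 alkyl group to palladium within the same molecule, and reductive elimination forms the A1–C7 bond. The closest known reaction type is the intramolecular B-alkyl Suzuki–Miyaura macrocyclization of an ω-(9-BBN)alkyl aryl or alkenyl halide. The 15-membered ring is closed by ring contraction: intramolecular transmetalation gives a 16-membered aryl(alkyl)palladacycle, from which reductive elimination expels the metal. No stereocentre is formed; C5 is racemic and is oxidized later. The step needs anti-Markovnikov hydroboration, secured by the bulk of 9-BBN next to the branched silyloxy-bearing C5; transfer of the primary alkyl group only, secured by the slow migration of the secondary bridgehead B–C bonds; reductive elimination ahead of β-hydride elimination, favoured by the wide bite angle of dppf; and ring closure ahead of chain growth, favoured by the low stationary concentration of 17 under slow addition.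

Step 11
Reactants: 18 racemic macrocyclic C5 silyl ether
Product: 19 racemic macrocyclic C5 alcohol (B2 OCH2OMe)
Conditions: Bu4NF, THF, rt
Reagents that add atoms: none
Why: Fluoride-mediated desilylation driven by the strength of the Si–F bond; the methoxymethyl ether, the methyl ethers and the diaryl ether are inert to fluoride.

Step 12
Reactants: 19 racemic macrocyclic C5 alcohol
Product: 20 juglanin A methoxymethyl ether (macrocyclic C5 ketone; B2 OCH2OMe)
Conditions: Dess–Martin periodinane, CH2Cl2, rt
Reagents that add atoms: none
Why: Dess–Martin oxidation of a secondary alcohol by ligand exchange at hypervalent iodine and loss of the carbinol hydrogen; the phenol is still masked, so the electron-rich ring B cannot be oxidized, and the only stereocentre disappears here.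

Step 13
Reactants: 20 juglanin A methoxymethyl ether
Product: 21 juglanin A
Conditions: HCl (conc., cat.), MeOH, 45 °C; aq NaHCO3 work-up
Reagents that add atoms: none
Why: Acid-catalysed cleavage of the acetal-type methoxymethyl ether through an oxocarbenium ion that methanol traps; the aryl methyl ethers, the diaryl ether and the ketone survive, and any dimethyl ketal formed reverts on aqueous work-up.

## Compound list

1 | 2-methoxyresorcinol | COc1c(O)cccc1O | starting material
2 | N-(2,4-dihydroxy-3-methoxybenzylidene)-N-methylmethanaminium chloride (not isolated) | C[N+](C)=Cc1ccc(O)c(OC)c1O.[Cl-] | intermediate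
3 | 2,4-dihydroxy-3-methoxybenzaldehyde | O=Cc1ccc(O)c(OC)c1O | intermediate
4 | 4-(benzyloxy)-2-hydroxy-3-methoxybenzaldehyde | O=Cc1ccc(OCc2ccccc2)c(OC)c1O | intermediate
5 | 4-(benzyloxy)-3-methoxy-2-(methoxymethoxy)benzaldehyde | O=Cc1ccc(OCc2ccccc2)c(OC)c1OCOC | intermediate
6 | (3-ethoxycarbonylpropyl)triphenylphosphonium bromide | CCOC(=O)CCC[P+](c1ccccc1)(c1ccccc1)c1ccccc1.[Br-] | starting material
7 | ethyl 4-(triphenylphosphoranylidene)butanoate (ylide, not isolated) | CCOC(=O)CCC=P(c1ccccc1)(c1ccccc1)c1ccccc1 | intermediate
8 | ethyl (Z)-5-[4-(benzyloxy)-3-methoxy-2-(methoxymethoxy)phenyl]pent-4-enoate (Z expected as the major isomer; the mixture is used) | CCOC(=O)CC/C=C\c1ccc(OCc2ccccc2)c(OC)c1OCOC | intermediate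
9 | ethyl 5-[4-hydroxy-3-methoxy-2-(methoxymethoxy)phenyl]pentanoate | CCOC(=O)CCCCc1ccc(O)c(OC)c1OCOC | intermediate
10 | (5-bromo-2-methoxyphenyl)boronic acid | COc1ccc(Br)cc1B(O)O | starting material
11 | ethyl 5-[4-(5-bromo-2-methoxyphenoxy)-3-methoxy-2-(methoxymethoxy)phenyl]pentanoate | CCOC(=O)CCCCc1ccc(Oc2cc(Br)ccc2OC)c(OC)c1OCOC | intermediate
12 | diisobutylaluminium hemiacetal of ester 11 (racemic, not isolated) | CCOC(CCCCc1ccc(Oc2cc(Br)ccc2OC)c(OC)c1OCOC)O[Al](CC(C)C)CC(C)C | intermediate
13 | 5-[4-(5-bromo-2-methoxyphenoxy)-3-methoxy-2-(methoxymethoxy)phenyl]pentanal | O=CCCCCc1ccc(Oc2cc(Br)ccc2OC)c(OC)c1OCOC | intermediate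
14 | vinylmagnesium bromide | C=C[Mg]Br | starting material
15 | rac-7-[4-(5-bromo-2-methoxyphenoxy)-3-methoxy-2-(methoxymethoxy)phenyl]hept-1-en-3-ol | C=CC(O)CCCCc1ccc(Oc2cc(Br)ccc2OC)c(OC)c1OCOC | intermediate
16 | rac-tert-butyl({7-[4-(5-bromo-2-methoxyphenoxy)-3-methoxy-2-(methoxymethoxy)phenyl]hept-1-en-3-yl}oxy)dimethylsilane | C=CC(O[Si](C)(C)C(C)(C)C)CCCCc1ccc(Oc2cc(Br)ccc2OC)c(OC)c1OCOC | intermediate
17 | racemic B-alkyl-9-borabicyclo[3.3.1]nonane from 16, boron on C7 (not isolated) | C(CC(O[Si](C)(C)C(C)(C)C)CCCCc1ccc(Oc2cc(Br)ccc2OC)c(OC)c1OCOC)B1C2CCCC1CCC2 | intermediate
18 | racemic macrocyclic silyl ether: juglanin A skeleton with CH–OSi(t-Bu)Me2 at C5 and OCH2OMe at B2 | COc1ccc2cc1Oc1ccc(c(OCOC)c1OC)CCCCC(O[Si](C)(C)C(C)(C)C)CC2 | intermediate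
19 | racemic macrocyclic alcohol: juglanin A skeleton with CH–OH at C5 and OCH2OMe at B2 | COc1ccc2cc1Oc1ccc(c(OCOC)c1OC)CCCCC(O)CC2 | intermediate
20 | juglanin A methoxymethyl ether | COc1ccc2cc1Oc1ccc(c(OCOC)c1OC)CCCCC(=O)CC2 | intermediate
21 | juglanin A | COc1ccc2cc1Oc1ccc(c(O)c1OC)CCCCC(=O)CC2 | target

## Step count and risk

Total: 13 steps. Longest linear sequence: 13 steps, from 1 to 21; compounds 6, 10 and 14 are bought and enter directly.

**Step 10 (key step).** The most likely failure is chain growth: intermolecular coupling to dimers and oligomers outruns ring closure, because the transition state for intramolecular transmetalation must already bend the para-bridged ring B. If transmetalation is slow, the reactive ends can also be lost by protodeboronation at C7 or hydrodebromination at A1.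
Fallback, from 9 back to 18: the ring is closed at the ether oxygen instead, and the A1–C7 bond is made between two molecules.
- Phenol 9 is silylated (TBSCl, imidazole, DMF) to the aryl silyl ether ester F1.
- F1 is reduced with i-Bu2AlH at −78 °C, through the aluminium hemiacetal F2 (not isolated), to the aldehyde F3.
- F3 is treated with vinylmagnesium bromide 14 to give the racemic allylic alcohol F4, which is silylated to the bis(silyl ether) F5.
- Hydroboration with 9-BBN gives the borane F6 (not isolated). It is coupled with 2-bromo-4-iodoanisole (COc1ccc(I)cc1Br) at the more reactive carbon–iodine bond (PdCl2(dppf), K3PO4, THF/DMF/H2O, rt) to give the linear aryl bromide F7.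
- K2CO3 in MeOH cleaves only the aryl silyl ether and gives the phenol F8.
- An intramolecular Ullmann diaryl ether synthesis (CuI, N,N-dimethylglycine, Cs2CO3, dioxane, 100 °C, high dilution) joins the B4 oxygen to A3 and gives 18.

**Step 6.** The most likely failure is slow aryl transfer between two partners that each carry an ortho methoxy group. The boronic acid is then used up by protodeboronation, oxidation and homocoupling before the ether forms.
Fallback, from 9 back to 11: ring A is attached by nucleophilic aromatic substitution and its methoxy group is made afterwards.
- The phenoxide of 9 displaces fluoride from 4-bromo-2-fluorobenzaldehyde (O=Cc1ccc(Br)cc1F; K2CO3, DMF, 90 °C) to give the aryloxy aldehyde F9.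
- Baeyer–Villiger (Dakin-type) oxidation with mCPBA in CH2Cl2 gives the aryl formate F10.
- K2CO3 in EtOH cleaves the formate to the phenol F11.
- Methylation (MeI, K2CO3, acetone) gives 11.

**Step 7.** The most likely failure is over-reduction. If the aluminium hemiacetal collapses before the quench, aldehyde is released in the presence of hydride and goes on to the primary alcohol, while some ester stays unreacted.
Fallback, from 11 back to 13: the ester is reduced completely with LiBH4 in THF/MeOH to the primary alcohol F12, which Dess–Martin periodinane in CH2Cl2 oxidizes to 13.

**Step 2.** The most likely failure is loss of regiocontrol. The methoxy group next to the 4-hydroxyl slows its alkylation, so the chelated hydroxyl, or both hydroxyls, may be alkylated.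
Fallback, from 3 back to 4: both hydroxyls are benzylated (BnBr in excess, K2CO3, DMF) to the bis(benzyl ether) F13. MgBr2·OEt2 in CH2Cl2/Et2O then removes only the benzyl group ortho to the formyl group, through a magnesium chelate between the carbonyl and the ortho oxygen, and gives 4.

## Further compounds

F1 | step 10 | ethyl 5-[4-(tert-butyldimethylsilyloxy)-3-methoxy-2-(methoxymethoxy)phenyl]pentanoate | CCOC(=O)CCCCc1ccc(O[Si](C)(C)C(C)(C)C)c(OC)c1OCOC
F2 | step 10 | diisobutylaluminium hemiacetal of ester F1 (racemic, not isolated) | CCOC(CCCCc1ccc(O[Si](C)(C)C(C)(C)C)c(OC)c1OCOC)O[Al](CC(C)C)CC(C)C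
F3 | step 10 | 5-[4-(tert-butyldimethylsilyloxy)-3-methoxy-2-(methoxymethoxy)phenyl]pentanal | O=CCCCCc1ccc(O[Si](C)(C)C(C)(C)C)c(OC)c1OCOC
F4 | step 10 | rac-7-[4-(tert-butyldimethylsilyloxy)-3-methoxy-2-(methoxymethoxy)phenyl]hept-1-en-3-ol | C=CC(O)CCCCc1ccc(O[Si](C)(C)C(C)(C)C)c(OC)c1OCOC
F5 | step 10 | racemic bis(tert-butyldimethylsilyl) ether of F4 | C=CC(O[Si](C)(C)C(C)(C)C)CCCCc1ccc(O[Si](C)(C)C(C)(C)C)c(OC)c1OCOC
F6 | step 10 | racemic B-alkyl-9-borabicyclo[3.3.1]nonane from F5 (not isolated) | C(CC(O[Si](C)(C)C(C)(C)C)CCCCc1ccc(O[Si](C)(C)C(C)(C)C)c(OC)c1OCOC)B1C2CCCC1CCC2
F7 | step 10 | racemic linear aryl bromide with aryl and alkyl silyl ethers (A1–C7 bond formed; Br at A3) | COc1ccc(CCC(O[Si](C)(C)C(C)(C)C)CCCCc2ccc(O[Si](C)(C)C(C)(C)C)c(OC)c2OCOC)cc1Br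
F8 | step 10 | racemic linear bromo phenol (free hydroxyl at B4; Br at A3) | COc1ccc(CCC(O[Si](C)(C)C(C)(C)C)CCCCc2ccc(O)c(OC)c2OCOC)cc1Br
F9 | step 6 | ethyl 5-[4-(5-bromo-2-formylphenoxy)-3-methoxy-2-(methoxymethoxy)phenyl]pentanoate | CCOC(=O)CCCCc1ccc(Oc2cc(Br)ccc2C=O)c(OC)c1OCOC
F10 | step 6 | ethyl 5-[4-(5-bromo-2-formyloxyphenoxy)-3-methoxy-2-(methoxymethoxy)phenyl]pentanoate | CCOC(=O)CCCCc1ccc(Oc2cc(Br)ccc2OC=O)c(OC)c1OCOC
F11 | step 6 | ethyl 5-[4-(5-bromo-2-hydroxyphenoxy)-3-methoxy-2-(methoxymethoxy)phenyl]pentanoate | CCOC(=O)CCCCc1ccc(Oc2cc(Br)ccc2O)c(OC)c1OCOC
F12 | step 7 | 5-[4-(5-bromo-2-methoxyphenoxy)-3-methoxy-2-(methoxymethoxy)phenyl]pentan-1-ol | OCCCCCc1ccc(Oc2cc(Br)ccc2OC)c(OC)c1OCOC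
F13 | step 2 | 2,4-bis(benzyloxy)-3-methoxybenzaldehyde | O=Cc1ccc(OCc2ccccc2)c(OC)c1OCc1ccccc1
A1 | alternative 1 | O-benzyl juglanin A ethylene ketal | COc1ccc2cc1Oc1ccc(c(OCc3ccccc3)c1OC)CCCCC1(OCCO1)CC2
A2 | alternative 1 | 3-aryloxy-4-methoxy-2-pyrone tethered to a terminal alkyne (ring B benzyl ether, C5 ethylene ketal) | C#CCCC1(OCCO1)CCCCc1ccc(OC2=C(OC)C=COC2=O)c(OC)c1OCc1ccccc1
A3 | alternative 2 | juglanin A acetate | COc1ccc2cc1Oc1ccc(c(OC(C)=O)c1OC)CCCCC(=O)CC2
A4 | alternative 2 | open-chain vinyl ketone with 2-arylethyl iodide on ring B (B2 acetate) | C=CC(=O)CCc1ccc(OC)c(Oc2ccc(CCI)c(OC(C)=O)c2OC)c1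
A5 | alternative 3 | macrocyclic E-enone benzyl ether | COc1ccc2cc1Oc1ccc(c(OCc3ccccc3)c1OC)CC/C=C/C(=O)CC2
A6 | alternative 3 | open-chain vinyl ketone with but-3-enyl group on ring B (B2 benzyl ether) | C=CC(=O)CCc1ccc(OC)c(Oc2ccc(CCC=C)c(OCc3ccccc3)c2OC)c1
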